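**Plan**
- Pyran numbering: O-1, C-2 (aryl), C-3 (CH2OAc), C-4 (CH2), C-5 (benzofuran-2-yl), C-6 (=CH–O).
- Enabling feature: C-3 carries two one-carbon arms, ring C-4 and the acetate CH2. A temporary bond from C-4 to the acetate oxygen ties them into a symmetric oxetane. The enol ether C-5=C-6 on benzofuran C-2 is a masked (benzofuran-2-yl)acetaldehyde, electrophilic at C-6 and nucleophilic at C-5.
- Retrosynthesis: remove the acetyl groups, then cut O-1–C-6 and C-4–C-5 together. This gives an (R)-aryl(oxetan-3-yl)methanol and a (benzofuran-2-yl)acetaldehyde diethyl acetal. The first is cut at the aryl–carbonyl bond, the second at benzofuran bonds C-3a–C-3 and O–C-2.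
- Forward order: the benzofuran ring is made first and the purchased oxetane ring is carried to the key step. The dihydropyran ring closes last, as the oxetane opens, and the freed oxygen is then acetylated.
- Stereochemistry: C-2 comes from catalytic asymmetric hydrogenation of the aryl oxetanyl ketone. C-3 comes from substrate-controlled choice between the two diastereotopic oxetane CH2 groups in the key step.
- Both phenols travel as acetates. These suppress benzylic ionisation at C-2 in the acid step and leave last by selective aminolysis.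

Key step: step 9

Assumption: oxetane-3-carboxylic acid, 4-bromo-2-methoxyphenol, 2-bromo-1,4-dimethoxybenzene and 4,4-diethoxybut-1-yne are taken as catalogue compounds.

**Step 1**
Reactants: 1 oxetane-3-carboxylic acid
Product: 3 N-methoxy-N-methyloxetane-3-carboxamide, via acyl imidazolide 2 (not isolated)
Conditions: CDI (1.1 equiv), CH2Cl2, rt; then MeNH(OMe)·HCl (1.2 equiv), rt
Reagents that add atoms: N,O-dimethylhydroxylamine hydrochloride, CNOC.Cl; 1,1'-carbonyldiimidazole, O=C(n1ccnc1)n1ccnc1 (its imidazole stays only in 2)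
Why: CDI-mediated amide coupling through the acyl imidazolide runs near neutrality, so the acid-sensitive oxetane survives.

**Step 2**
Reactants: 3 N-methoxy-N-methyloxetane-3-carboxamide; 4 4-bromo-2-methoxyphenol
Product: 6 (4-hydroxy-3-methoxyphenyl)(oxetan-3-yl)methanone, via dilithio species 5 (not isolated)
Conditions: 4 (1.2 equiv), t-BuLi (3.6 equiv), THF, −78 °C; then 3 (1.0 equiv), −78 to 0 °C; aq NH4Cl
Reagents that add atoms: tert-butyllithium, [Li]C(C)(C)C (its lithium stays only in 5)
Why: Phenol deprotonation and irreversible bromine–lithium exchange give the aryllithium, which adds once to the N-methoxy-N-methylamide (Weinreb ketone synthesis), and an oxetane is inert to organolithiums at low temperature without a Lewis acid.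

**Step 3**
Reactants: 6 (4-hydroxy-3-methoxyphenyl)(oxetan-3-yl)methanone
Product: 7 2-methoxy-4-(oxetane-3-carbonyl)phenyl acetate
Conditions: Ac2O (1.2 equiv), Et3N, DMAP (5 mol %), CH2Cl2, 0 °C
Reagents that add atoms: acetic anhydride, CC(=O)OC(C)=O
Why: DMAP-catalysed O-acetylation of the only nucleophilic group, which also lowers the donor power of the aryl ring for step 9.

**Step 4**
Reactants: 7 2-methoxy-4-(oxetane-3-carbonyl)phenyl acetate
Product: 8 4-[(R)-hydroxy(oxetan-3-yl)methyl]-2-methoxyphenyl acetate
Conditions: RuH(BH4)[(S)-xylbinap][(S,S)-dpen] (0.2 mol %), H2 (8 atm), i-PrOH, 25 °C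
Reagents that add atoms: none
Why: Noyori asymmetric hydrogenation of an aryl sec-alkyl ketone by outer-sphere Ru–H/N–H transfer, in which the (S)/(S,S) catalyst that gives (R)-1-arylalkanols should set C-2 as R, while the base-free borohydride precatalyst spares the aryl acetate and avoids enolisation next to the oxetane.

**Step 5**
Reactants: 9 2-bromo-1,4-dimethoxybenzene
Product: 10 1-(4-bromo-2,5-dimethoxyphenyl)ethanone
Conditions: AcCl (1.2 equiv), AlCl3 (1.3 equiv), CH2Cl2, 0 °C
Reagents that add atoms: acetyl chloride, CC(=O)Cl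
Why: Friedel–Crafts acylation goes para to bromine and ortho to a methoxy group, the least hindered activated position.

**Step 6**
Reactants: 10 1-(4-bromo-2,5-dimethoxyphenyl)ethanone
Product: 11 1-(4-bromo-2,5-dihydroxyphenyl)ethanone
Conditions: BBr3 (3 equiv), CH2Cl2, −78 °C to rt; then H2O
Reagents that add atoms: none
Why: Lewis-acid cleavage of both aryl methyl ethers with BBr3, to which the ketone and the aryl bromide are inert.

**Step 7**
Reactants: 11 1-(4-bromo-2,5-dihydroxyphenyl)ethanone; 12 4,4-diethoxybut-1-yne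
Product: 14 1-[2-(2,2-diethoxyethyl)-5-hydroxy-1-benzofuran-6-yl]ethanone, via alkynyl hydroquinone 13 (not isolated)
Conditions: PdCl2(PPh3)2 (5 mol %), CuI (10 mol %), Et3N, DMF, 80 °C, argon
Reagents that add atoms: none
Why: Sonogashira coupling at the C–Br bond activated by the para acetyl group is followed by 5-endo-dig addition of the neighbouring phenol to the metal-activated alkyne (one-pot benzofuran heteroannulation), while the other phenol is hydrogen-bonded to the acetyl group and out of reach, and the acetal is stable to base.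

**Step 8**
Reactants: 14 1-[2-(2,2-diethoxyethyl)-5-hydroxy-1-benzofuran-6-yl]ethanone
Product: 15 6-acetyl-2-(2,2-diethoxyethyl)-1-benzofuran-5-yl acetate
Conditions: Ac2O (1.5 equiv), Et3N, DMAP (10 mol %), CH2Cl2, rt
Reagents that add atoms: acetic anhydride, CC(=O)OC(C)=O
Why: DMAP-catalysed acetylation overcomes the hydrogen bond of the chelated phenol and leaves the acetal untouched under basic conditions.

**Step 9**
Reactants: 8 4-[(R)-hydroxy(oxetan-3-yl)methyl]-2-methoxyphenyl acetate; 15 6-acetyl-2-(2,2-diethoxyethyl)-1-benzofuran-5-yl acetate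
Product: 19 4-[(2R,3S)-5-(6-acetyl-5-acetoxy-1-benzofuran-2-yl)-3-(hydroxymethyl)-3,4-dihydro-2H-pyran-2-yl]-2-methoxyphenyl acetate, via mixed acetal 16 (not isolated), via acyclic enol ether 17 (not isolated), via ring oxocarbenium ion 18 (not isolated)
Conditions: 8 (1.1 equiv), 15 (1.0 equiv), HNTf2 (10 mol %), 5 Å MS, CH2Cl2 (0.02 M), 0 °C to rt; then Et3N
Reagents that add atoms: none
Why: Proposed new method: HNTf2 exchanges one ethoxy group of 15 for the carbinol oxygen of 8 (O-1–C-6 bond, mixed acetal 16) and, as the sieves take up ethanol, expels the second one to give the benzofuran-conjugated enol ether 17, whose nucleophilic carbon C-5 attacks from the rear one CH2 of the protonated oxetane (C-4–C-5 bond), so that the strained C-4–O bond breaks and ring oxocarbenium ion 18 loses H-5 to give the conjugated enol ether 19 with the former oxetane oxygen as a free primary alcohol. The closest known reaction types are the BF3-catalysed rearrangement of oxetan-3-ylmethyl esters to bicyclic OBO ortho esters (same tether length, C=O in place of C=C as the π-nucleophile), the acid-catalysed intramolecular desymmetrising opening of 3-substituted oxetanes to six-membered heterocycles, and the LiNTf2- or silyl-triflimide-catalysed opening of oxetanes by silyl ketene acetals, and the new element is an alkyl enol ether made in situ as the carbon nucleophile. The dihydropyran closes in the favoured 6-(enolendo)-exo-tet mode, driven by release of the oxetane strain. C-2 is not touched, and the new stereocentre C-3 is set by the choice between the two diastereotopic oxetane CH2 groups: the nearly planar four-membered ring holds the remaining CH2–O arm anti to the incoming C-5, that is equatorial on the half-chair transition state, so the CH2 that reacts should be the one that also leaves the C-2 aryl group equatorial, which gives the trans (2R,3S) isomer. The step needs opening at the oxetane CH2 instead of ionisation of the benzylic C-2–O bond, which the electron-poor 4-acetoxy group secures, and it needs carbon attack instead of capture by an oxygen nucleophile or self-condensation, which the acetal in place of the free aldehyde, the sieves, high dilution and the reversibility of every event before the ring opening should secure.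

**Step 10**
Reactants: 19 4-[(2R,3S)-5-(6-acetyl-5-acetoxy-1-benzofuran-2-yl)-3-(hydroxymethyl)-3,4-dihydro-2H-pyran-2-yl]-2-methoxyphenyl acetate
Product: 20 [(2R,3S)-2-(4-acetoxy-3-methoxyphenyl)-5-(6-acetyl-5-acetoxy-1-benzofuran-2-yl)-3,4-dihydro-2H-pyran-3-yl]methyl acetate
Conditions: Ac2O (1.5 equiv), pyridine, DMAP (5 mol %), CH2Cl2, 0 °C to rt
Reagents that add atoms: acetic anhydride, CC(=O)OC(C)=O
Why: Basic DMAP-catalysed acetylation of the primary alcohol leaves the acid-sensitive enol ether and both stereocentres untouched.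

**Step 11**
Reactants: 20 [(2R,3S)-2-(4-acetoxy-3-methoxyphenyl)-5-(6-acetyl-5-acetoxy-1-benzofuran-2-yl)-3,4-dihydro-2H-pyran-3-yl]methyl acetate
Product: 21 propolis-benzofuran A
Conditions: pyrrolidine (2.2 equiv), THF, 0 °C; then pH 6 phosphate buffer
Reagents that add atoms: none
Why: Chemoselective aminolysis, in which the two aryl acetates with their phenoxide leaving groups react with a secondary amine far faster than the primary alkyl acetate, and neither stereocentre is involved.

**Compound list**
1 | oxetane-3-carboxylic acid | OC(=O)C1COC1 | starting material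
2 | 1-(oxetane-3-carbonyl)imidazole (acyl imidazolide) | O=C(C1COC1)n1ccnc1 | intermediate
3 | N-methoxy-N-methyloxetane-3-carboxamide | CON(C)C(=O)C1COC1 | intermediate
4 | 4-bromo-2-methoxyphenol | COc1cc(Br)ccc1O | starting material
5 | lithium 4-lithio-2-methoxyphenoxide (dilithio species) | COc1cc([Li])ccc1O[Li] | intermediate
6 | (4-hydroxy-3-methoxyphenyl)(oxetan-3-yl)methanone | COc1cc(C(=O)C2COC2)ccc1O | intermediate
7 | 2-methoxy-4-(oxetane-3-carbonyl)phenyl acetate | COc1cc(C(=O)C2COC2)ccc1OC(C)=O | intermediate
8 | 4-[(R)-hydroxy(oxetan-3-yl)methyl]-2-methoxyphenyl acetate | COc1cc([C@H](O)C2COC2)ccc1OC(C)=O | intermediate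
9 | 2-bromo-1,4-dimethoxybenzene | COc1ccc(OC)c(Br)c1 | starting material
10 | 1-(4-bromo-2,5-dimethoxyphenyl)ethanone | CC(=O)c1cc(OC)c(Br)cc1OC | intermediate
11 | 1-(4-bromo-2,5-dihydroxyphenyl)ethanone | CC(=O)c1cc(O)c(Br)cc1O | intermediate
12 | 4,4-diethoxybut-1-yne | C#CCC(OCC)OCC | starting material
13 | 1-[4-(4,4-diethoxybut-1-yn-1-yl)-2,5-dihydroxyphenyl]ethanone | CCOC(CC#Cc1cc(O)c(C(C)=O)cc1O)OCC | intermediate
14 | 1-[2-(2,2-diethoxyethyl)-5-hydroxy-1-benzofuran-6-yl]ethanone | CCOC(Cc1cc2cc(O)c(C(C)=O)cc2o1)OCC | intermediate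
15 | 6-acetyl-2-(2,2-diethoxyethyl)-1-benzofuran-5-yl acetate | CCOC(Cc1cc2cc(OC(C)=O)c(C(C)=O)cc2o1)OCC | intermediate
16 | 4-[(R)-[2-(6-acetyl-5-acetoxy-1-benzofuran-2-yl)-1-ethoxyethoxy](oxetan-3-yl)methyl]-2-methoxyphenyl acetate (mixed acetal, both epimers at the acetal carbon) | COc1cc([C@H](OC(Cc2cc3cc(OC(C)=O)c(C(C)=O)cc3o2)OCC)C2COC2)ccc1OC(C)=O | intermediate
17 | 4-[(R)-{[(E)-2-(6-acetyl-5-acetoxy-1-benzofuran-2-yl)ethenyl]oxy}(oxetan-3-yl)methyl]-2-methoxyphenyl acetate (E drawn, either geometry can cyclise) | COc1cc([C@H](O/C=C/c2cc3cc(OC(C)=O)c(C(C)=O)cc3o2)C2COC2)ccc1OC(C)=O | intermediate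
18 | (2R,3S)-2-(4-acetoxy-3-methoxyphenyl)-5-(6-acetyl-5-acetoxy-1-benzofuran-2-yl)-3-(hydroxymethyl)-2,3,4,5-tetrahydropyrylium, cation of the triflimide salt (C-5 unassigned) | COc1cc([C@@H]2[O+]=CC(c3cc4cc(OC(C)=O)c(C(C)=O)cc4o3)C[C@H]2CO)ccc1OC(C)=O | intermediate
19 | 4-[(2R,3S)-5-(6-acetyl-5-acetoxy-1-benzofuran-2-yl)-3-(hydroxymethyl)-3,4-dihydro-2H-pyran-2-yl]-2-methoxyphenyl acetate | COc1cc([C@@H]2OC=C(c3cc4cc(OC(C)=O)c(C(C)=O)cc4o3)C[C@H]2CO)ccc1OC(C)=O | intermediate
20 | [(2R,3S)-2-(4-acetoxy-3-methoxyphenyl)-5-(6-acetyl-5-acetoxy-1-benzofuran-2-yl)-3,4-dihydro-2H-pyran-3-yl]methyl acetate | COc1cc([C@@H]2OC=C(c3cc4cc(OC(C)=O)c(C(C)=O)cc4o3)C[C@H]2COC(C)=O)ccc1OC(C)=O | intermediate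
21 | propolis-benzofuran A, [(2R,3S)-5-(6-acetyl-5-hydroxy-1-benzofuran-2-yl)-2-(4-hydroxy-3-methoxyphenyl)-3,4-dihydro-2H-pyran-3-yl]methyl acetate | COc1cc([C@@H]2OC=C(c3cc4cc(O)c(C(C)=O)cc4o3)C[C@H]2COC(C)=O)ccc1O | target

Total step count: 11. Longest linear sequence: 7 steps (steps 1–4 or steps 5–8, then steps 9–11).

**Steps most likely to fail**

1. **Step 9 (proposed new method).**
   - What may go wrong: an acetal oxygen or liberated ethanol may capture the activated oxetane before C-5 attacks. The enol ether may self-condense under acid. Discrimination between the two oxetane CH2 groups may be weak. The freed alcohol may add back to the new enol ether.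
   - Fallback, by known chemistry, from 15 back to 20:
     - The acetal of 15 is hydrolysed (TFA, wet CH2Cl2, 0 °C) to 6-acetyl-2-(2-oxoethyl)-1-benzofuran-5-yl acetate F1.
     - Eschenmoser's salt and Et3N in CH2Cl2 give the Mannich base F2. It loses dimethylamine in the flask to give 6-acetyl-2-(3-oxoprop-1-en-2-yl)-1-benzofuran-5-yl acetate F3.
     - Commercial (E)-coniferyl alcohol is acetylated (Ac2O, pyridine) to (E)-coniferyl diacetate F4.
     - A thermal inverse-electron-demand hetero-Diels–Alder reaction of heterodiene F3 with an excess of F4 (toluene, 120 °C, BHT) forms O-1–C-2 and C-3–C-4 suprafacially. The E alkene should therefore give only the trans isomer, as the racemic triacetate F5.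
     - Preparative HPLC on a chiral stationary phase then delivers 20.

2. **Step 7.**
   - What may go wrong: oxidative addition into the electron-rich bromophenoxide may be slow. The free hydroquinone may be oxidised by adventitious air and copper. Base may shift the alkyne to an allene before ring closure.
   - Fallback, from 11 back to 14:
     - Coupling and ring closure are separated and the phenols are masked. Ac2O and pyridine convert 11 into 2-acetyl-5-bromo-1,4-phenylene diacetate F6.
     - The electron-poor bromide F6 undergoes Sonogashira coupling with 12 (PdCl2(PPh3)2, CuI, Et3N, THF, 60 °C) to give 2-acetyl-5-(4,4-diethoxybut-1-yn-1-yl)-1,4-phenylene diacetate F7.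
     - K2CO3 in MeOH at 50 °C removes both acetates. The liberated 13 closes by base-mediated 5-endo-dig addition to 14.

3. **Step 11.**
   - What may go wrong: the primary acetate may also be lost. Once the guaiacyl phenol is free, base may open the ring at C-2 through para-quinone-methide formation, with epimerisation at C-2.
   - Fallback, from 19 back to 21:
     - The order is reversed, so that selectivity rests on an acylation instead of a deacylation. Pyrrolidine (2.2 equiv, THF, 0 °C) removes the two aryl acetates of 19, which holds no alkyl acetate.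
     - This gives 1-{5-hydroxy-2-[(2R,3S)-2-(4-hydroxy-3-methoxyphenyl)-3-(hydroxymethyl)-3,4-dihydro-2H-pyran-5-yl]-1-benzofuran-6-yl}ethanone F8.
     - Immobilised Candida antarctica lipase B with vinyl acetate (THF/MTBE, 30 °C) acetylates the primary alcohol and not the phenols, under neutral conditions, to give 21.

**Further compounds**
F1 | step 9 | 6-acetyl-2-(2-oxoethyl)-1-benzofuran-5-yl acetate | O=CCc1cc2cc(OC(C)=O)c(C(C)=O)cc2o1
F2 | step 9 | 6-acetyl-2-[1-(dimethylamino)-3-oxopropan-2-yl]-1-benzofuran-5-yl acetate (Mannich base) | CN(C)CC(C=O)c1cc2cc(OC(C)=O)c(C(C)=O)cc2o1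
F3 | step 9 | 6-acetyl-2-(3-oxoprop-1-en-2-yl)-1-benzofuran-5-yl acetate | C=C(C=O)c1cc2cc(OC(C)=O)c(C(C)=O)cc2o1
F4 | step 9 | (E)-coniferyl diacetate, 4-[(E)-3-acetoxyprop-1-en-1-yl]-2-methoxyphenyl acetate | COc1cc(/C=C/COC(C)=O)ccc1OC(C)=O
F5 | step 9 | racemic trans triacetate (20 and its enantiomer) | COc1cc([C@@H]2OC=C(c3cc4cc(OC(C)=O)c(C(C)=O)cc4o3)C[C@H]2COC(C)=O)ccc1OC(C)=O.COc1cc([C@H]2OC=C(c3cc4cc(OC(C)=O)c(C(C)=O)cc4o3)C[C@@H]2COC(C)=O)ccc1OC(C)=O
F6 | step 7 | 2-acetyl-5-bromo-1,4-phenylene diacetate | CC(=O)c1cc(OC(C)=O)c(Br)cc1OC(C)=O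
F7 | step 7 | 2-acetyl-5-(4,4-diethoxybut-1-yn-1-yl)-1,4-phenylene diacetate | CCOC(CC#Cc1cc(OC(C)=O)c(C(C)=O)cc1OC(C)=O)OCC
F8 | step 11 | 1-{5-hydroxy-2-[(2R,3S)-2-(4-hydroxy-3-methoxyphenyl)-3-(hydroxymethyl)-3,4-dihydro-2H-pyran-5-yl]-1-benzofuran-6-yl}ethanone | COc1cc([C@@H]2OC=C(c3cc4cc(O)c(C(C)=O)cc4o3)C[C@H]2CO)ccc1O
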